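**Strategy.** The target is a 20-membered cyclophane. An ether oxygen joins C-5 of ring A (the monohydroxy ring) to C-1 of ring B (the dihydroxy ring), and a saturated C14 chain spans C-3 of ring A and C-6 of ring B. The route disconnects the unfunctionalised CH2–CH2 bond between chain carbons 11 and 12, counted from ring B. Ring-closing metathesis of an open diaryl ether with a but-3-enyl arm on ring A and a dodec-11-enyl arm on ring B closes the macrocycle as a C=C bond at that site. The bridge has no stereocentre or functional group, so the olefin is a traceless handle, erased by the final hydrogenation that also cleaves all three benzyl ethers.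

Key step: step 6

Remark: the olefin from step 6 is expected as an E/Z mixture, which does not matter because step 7 saturates it. Compounds 1, 2, 9 and 10 (as a 0.5 M THF solution) are taken as catalogue materials.

**Step 1**
Reactants: 1 3,5-bis(benzyloxy)benzyl bromide; 2 11-bromoundec-1-ene
Product: 4 1,3-bis(benzyloxy)-5-(dodec-11-en-1-yl)benzene, via undec-10-en-1-ylmagnesium bromide 3 (not isolated)
Conditions: 2, Mg, THF, rt → 40 °C; then 1, Li2CuCl4 (3 mol%), THF, –10 °C → rt
Reagents that add atoms: none
Why: Kochi-type copper-catalysed sp3–sp3 coupling of a primary alkyl Grignard reagent with a reactive benzylic bromide should proceed cleanly, and the remote terminal alkene and the aryl benzyl ethers are inert to Grignard formation and to the cuprate.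

**Step 2**
Reactants: 4 1,3-bis(benzyloxy)-5-(dodec-11-en-1-yl)benzene
Product: 6 2,4-bis(benzyloxy)-6-(dodec-11-en-1-yl)benzaldehyde, via benzylidene-dimethyliminium chloride 5 (not isolated)
Conditions: POCl3, DMF, 0 °C → 65 °C; then ice/H2O, rt
Reagents that add atoms: N,N-dimethylformamide CN(C)C=O; water O
Why: Vilsmeier–Haack formylation of a 5-alkylresorcinol diether is expected at the position para to one benzyloxy group and ortho to the alkyl chain rather than at the carbon flanked by both ethers, and the isolated alkene does not react with the chloroiminium ion.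

**Step 3**
Reactants: 6 2,4-bis(benzyloxy)-6-(dodec-11-en-1-yl)benzaldehyde
Product: 8 2,4-bis(benzyloxy)-6-(dodec-11-en-1-yl)phenol, via aryl formate 7 (not isolated)
Conditions: 30% aq. H2O2, H2SO4 (cat.), MeOH, 0 °C → rt
Reagents that add atoms: hydrogen peroxide OO
Why: Acid-catalysed Dakin oxidation (Baeyer–Villiger type): the electron-rich, di-ortho-substituted aryl group migrates to oxygen and the formate is methanolysed in the flask, while hydrogen peroxide without a peracid should leave the terminal alkene and the benzyl ethers untouched.

**Step 4**
Reactants: 9 1-(benzyloxy)-3,5-dibromobenzene; 10 but-3-en-1-ylzinc bromide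
Product: 11 1-(benzyloxy)-3-bromo-5-(but-3-en-1-yl)benzene
Conditions: 9 (3 equiv), 10 (0.5 M in THF, 1 equiv), Pd(dppf)Cl2 (3 mol%), THF, 50 °C
Reagents that add atoms: none
Why: Negishi sp2–sp3 coupling with the dibromide in excess should stop at mono-alkylation, and a primary alkylzinc with the dppf ligand couples without β-hydride elimination or alkene migration.

**Step 5**
Reactants: 8 2,4-bis(benzyloxy)-6-(dodec-11-en-1-yl)phenol; 11 1-(benzyloxy)-3-bromo-5-(but-3-en-1-yl)benzene
Product: 12 1,5-bis(benzyloxy)-2-[3-(benzyloxy)-5-(but-3-en-1-yl)phenoxy]-3-(dodec-11-en-1-yl)benzene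
Conditions: CuI (10 mol%), picolinic acid (20 mol%), K3PO4, DMSO, 90 °C, Ar
Reagents that add atoms: none
Why: Ullmann-type Cu(I)/picolinic acid diaryl ether synthesis is suited to di-ortho-substituted phenols when the aryl bromide is unhindered, as the 3,5-disubstituted bromide 11 is, and the argon atmosphere protects the electron-rich phenol.

**Step 6**
Reactants: 12 1,5-bis(benzyloxy)-2-[3-(benzyloxy)-5-(but-3-en-1-yl)phenoxy]-3-(dodec-11-en-1-yl)benzene
Product: 13 tri-O-benzyl macrocyclic alkene (20-membered diaryl ether cyclophane, C11=C12 double bond in the C14 bridge counted from ring B, E/Z mixture)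
Conditions: Grubbs II (7.5 mol%), 1,4-benzoquinone (15 mol%), CH2Cl2 (1 mM), 40 °C
Reagents that add atoms: none
Why: Ring-closing olefin metathesis by the Chauvin mechanism: the Ru benzylidene initiates at one of the two monosubstituted terminal alkenes, and [2+2] cycloaddition of the resulting Ru alkylidene onto the other alkene followed by cycloreversion of the ruthenacyclobutane joins the internal CH of the but-3-enyl arm to the internal CH of the dodec-11-enyl arm and expels ethylene. The closest known reaction type is RCM macrocyclisation of α,ω-dienes to strain-free large-ring cycloalkenes and cyclophanes. The one ring closed is the 20-membered ring (three atoms of ring A, the ether oxygen, two atoms of ring B and the fourteen bridge carbons), formed by end-to-end closure of the two chain termini and made irreversible by loss of ethylene. No stereocentre is created, and the E/Z ratio of the new olefin is irrelevant because it is hydrogenated in step 7. The step needs intramolecular closure to win over acyclic diene oligomerisation and needs the double bonds not to migrate before closure; high dilution, the hinge-like diaryl ether (ortho attachment on ring B, meta on ring A) that holds both arms on one side, the absence of any other olefin or Lewis-basic group, and the benzoquinone additive that scavenges Ru hydrides should secure this.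

**Step 7**
Reactants: 13 tri-O-benzyl macrocyclic alkene
Product: 14 target macrocyclic triol (CNP0173380.0)
Conditions: H2 (1 atm), 10% Pd/C, EtOAc/EtOH, rt
Reagents that add atoms: none
Why: Heterogeneous catalytic hydrogenation should saturate the disubstituted olefin of either geometry and hydrogenolyse the three aryl benzyl ethers in the same operation, while the diaryl ether and the arenes are stable at 1 atm and room temperature.

**Compound list**
1 | 3,5-bis(benzyloxy)benzyl bromide | BrCc1cc(OCc2ccccc2)cc(OCc2ccccc2)c1 | starting material
2 | 11-bromoundec-1-ene | C=CCCCCCCCCCBr | starting material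
3 | undec-10-en-1-ylmagnesium bromide | C=CCCCCCCCCC[Mg]Br | intermediate
4 | 1,3-bis(benzyloxy)-5-(dodec-11-en-1-yl)benzene | C=CCCCCCCCCCCc1cc(OCc2ccccc2)cc(OCc2ccccc2)c1 | intermediate
5 | N-[2,4-bis(benzyloxy)-6-(dodec-11-en-1-yl)benzylidene]-N-methylmethanaminium chloride | C[N+](C)=Cc1c(OCc2ccccc2)cc(OCc2ccccc2)cc1CCCCCCCCCCC=C.[Cl-] | intermediate
6 | 2,4-bis(benzyloxy)-6-(dodec-11-en-1-yl)benzaldehyde | O=Cc1c(OCc2ccccc2)cc(OCc2ccccc2)cc1CCCCCCCCCCC=C | intermediate
7 | 2,4-bis(benzyloxy)-6-(dodec-11-en-1-yl)phenyl formate | O=COc1c(OCc2ccccc2)cc(OCc2ccccc2)cc1CCCCCCCCCCC=C | intermediate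
8 | 2,4-bis(benzyloxy)-6-(dodec-11-en-1-yl)phenol | Oc1c(OCc2ccccc2)cc(OCc2ccccc2)cc1CCCCCCCCCCC=C | intermediate
9 | 1-(benzyloxy)-3,5-dibromobenzene | Brc1cc(Br)cc(OCc2ccccc2)c1 | starting material
10 | but-3-en-1-ylzinc bromide | C=CCC[Zn]Br | starting material
11 | 1-(benzyloxy)-3-bromo-5-(but-3-en-1-yl)benzene | C=CCCc1cc(Br)cc(OCc2ccccc2)c1 | intermediate
12 | 1,5-bis(benzyloxy)-2-[3-(benzyloxy)-5-(but-3-en-1-yl)phenoxy]-3-(dodec-11-en-1-yl)benzene | C=CCCc1cc(OCc2ccccc2)cc(Oc2c(OCc3ccccc3)cc(OCc3ccccc3)cc2CCCCCCCCCCC=C)c1 | intermediate
13 | tri-O-benzyl macrocyclic alkene (20-membered ring, bridge olefin between chain carbons 11 and 12 from ring B, E/Z mixture) | O(Cc1ccccc1)c1cc2cc(c1)Oc1c(OCc3ccccc3)cc(OCc3ccccc3)cc1CCCCCCCCCCC=CCC2 | intermediate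
14 | macrocyclic diaryl ether triol with saturated C14 bridge (CNP0173380.0) | Oc1cc2cc(c1)Oc1c(O)cc(O)cc1CCCCCCCCCCCCCC2 | target

**Step count.** Total: 7 steps. Longest linear sequence: 6 steps (1, 2, 3, 5, 6, 7).

**Steps most likely to fail**

Step 6. Intermolecular metathesis may outrun closure of the 20-membered ring and give dimers and oligomers. Ruthenium hydride species may also shift a double bond before closure, which would give ring-contracted homologues that are hard to remove after hydrogenation. The fallback sets out from 12 and forms the same bond by carbonyl coupling. Oxidative cleavage of both terminal alkenes (OsO4 cat., NaIO4, 2,6-lutidine, dioxane/H2O) should give the dialdehyde F1. Intramolecular McMurry coupling of F1 (TiCl3/Zn–Cu, DME, reflux, syringe-pump addition) should join the two formyl carbons and return to the route at 13. Because the closure carbons are fixed as carbonyl groups, chain walking cannot occur.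

Step 5. Carbon–oxygen bond formation at the di-ortho-substituted, electron-rich phenoxide may be slow, so that hydrodebromination of the bromide and oxidative decay of the phenol take over at 90 °C. The fallback sets out from 11. Bromine–lithium exchange (n-BuLi, THF, –78 °C), borylation with B(OiPr)3 and acidic work-up should give the boronic acid F2. Chan–Lam–Evans coupling of F2 with 8 (Cu(OAc)2, pyridine, 4 Å molecular sieves, CH2Cl2, rt, dry air) runs at room temperature, is known to accept 2,6-disubstituted phenols, and comes back to the route at 12.

Step 3. Aryl migration may compete with hydride migration to the benzoic acid, and the very electron-rich phenol may be oxidised further under acidic peroxide. The fallback sets out from 4 and bypasses steps 2 and 3. Bromination with NBS (MeCN, 0 °C) is expected at the same ring position as the formylation and should give the aryl bromide F3. Bromine–lithium exchange (n-BuLi, THF, –78 °C) and trapping with B(OMe)3 should give the dimethyl boronate F4, which is not isolated. Oxidation with one equivalent of H2O2 in aqueous NaOH at 0 °C, followed by acidification, returns to the route at 8.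

**Further compounds**
F1 | step 6 | 3-{3-(benzyloxy)-5-[2,4-bis(benzyloxy)-6-(11-oxoundecyl)phenoxy]phenyl}propanal | O=CCCc1cc(OCc2ccccc2)cc(Oc2c(OCc3ccccc3)cc(OCc3ccccc3)cc2CCCCCCCCCCC=O)c1
F2 | step 5 | [3-(benzyloxy)-5-(but-3-en-1-yl)phenyl]boronic acid | OB(O)c1cc(CCC=C)cc(OCc2ccccc2)c1
F3 | step 3 | 1,5-bis(benzyloxy)-2-bromo-3-(dodec-11-en-1-yl)benzene | Brc1c(OCc2ccccc2)cc(OCc2ccccc2)cc1CCCCCCCCCCC=C
F4 | step 3 | dimethyl [2,4-bis(benzyloxy)-6-(dodec-11-en-1-yl)phenyl]boronate | COB(OC)c1c(OCc2ccccc2)cc(OCc2ccccc2)cc1CCCCCCCCCCC=C
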